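## The problem

The target (16) is built from two trans-fused 2,2-dimethyloxepane–cyclohexene bicycles. Each half is numbered O1, C2 (CMe2), C3, C4, C5, C6 (quaternary, methyl), C7 (OCH) around the oxepane and C6–C11 around the carbocycle. The halves are joined from C11 to C11′ through the C12–C13 ethylene bridge and differ only at C3, a ketone in one and an (R)-carbinol in the other. In each half the quaternary C6 (S) sits between the ether carbon C7 (S) and the tetrasubstituted C10=C11 alkene, so the most crowded centre, a hindered alkene and the bridge all converge on neighbouring atoms. The C7 oxygen must be cis to the C6 methyl and trans to the C5 chain (trans ring fusion). C6 can control C7 if the C7 ketone is reduced in a rigid bicycle in which the C6 methyl is axial. C3 is too remote from C6/C7 to be left to substrate control and needs a reagent-controlled reduction. The O1–C2 bond joins a neopentyl-type secondary carbon to a tertiary carbon and cannot be made by substitution at either; it has to come from chemistry at the C7 hydroxyl before the ring exists. The tetrasubstituted alkenes would migrate or cyclise under strong acid and should not be exposed to the hydrogenation a C12–C13 multiple bond would require. The two C3 sites differ only in oxidation level, which forces one differentiation of equivalent positions. The feature that opens the molecule is that each C3 carbonyl lies between the fully substituted C2 and the C4 methylene: C3–C4 is the bond of a Claisen condensation between a C6 propanoate arm and a C7-bound 2-alkoxyisobutyrate, and only the propanoate can enolise.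

## Retrosynthesis

**16 ⇒ 15 (C3–H).** The carbinol is traced to the C2-symmetric diketone 15, so every earlier intermediate can be symmetric and each operation serves both halves. The forward step must reduce one of two equivalent ketones with catalyst control, giving the (3R) configuration; unreacted 15 and over-reduced diol are recycled.

**15 ⇒ 14 (C4–CO2Me).** Adding a methoxycarbonyl group at C4 and C4′ gives the bis(β-keto ester) 14. This costs one neutral dealkoxycarbonylation forward and exposes the Claisen bond.

**14 ⇒ 13 (C3–C4 and C3′–C4′, both oxepanones).** Cutting the two C3–C4 bonds gives tetraester 13. Against cutting O1–C2 or O1–C7, this cut removes both seven-membered rings with plain C–C bond formation, leaves the hindered ether linkages in place beforehand, and has only one possible regiochemistry. The precursor is monocyclic in each half. The forward reaction needs only intramolecular preference, secured by dilution.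

**13 ⇒ 9 + 11 (C13–C11′, via 12).** The bridge is cut at one sp3–sp2 bond, giving enol triflate 9 and alkylborane 12, the hydroboration product of diene 11. An alkyne linchpin between two triflates would need a later chemoselective saturation beside two tetrasubstituted alkenes. The sp3–sp2 coupling gives the saturated bridge directly, and both partners come from the same triflate.

**11 ⇒ 9 + 10 (C11–C12).** The vinyl group of 11 comes from triflate 9 and vinylstannane 10. The demand is a cross-coupling at a tetrasubstituted triflate next to C6.

**9 ⇒ 8 (C11–O).** The triflate is the enol derivative of ketone 8. Because C6 is quaternary, the ketone enolises only toward C10, so the alkene position is fixed.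

**8 ⇒ 7 ⇒ 6 (C10–CH3 and C2–CH3).** Both methyl groups are removed together, leaving keto acid 6, which carries a 2-alkoxypropanoate on the C7 oxygen. The free acid matters: as a carboxylate the propanoic chain does not enolise, so C4 is protected while the ketone and the alkoxy ester are methylated in one operation; esterification then gives 8.

**6 ⇒ 5 (oxidative ring cleavage).** The C11 ketone and the three-carbon acid chain are the two ends of a cleaved cyclohexenone, which leads to bicyclic enone 5. The chain arrives at the right length and oxidation level from a ring, with no homologation at the neopentyl position.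

**5 ⇒ 2 + 4 (C7O–C bond).** The ether is cut between oxygen and the propanoate carbon, giving alcohol 2 and diazo ester 4 (from β-keto ester 3 by diazo transfer). Carbenoid O–H insertion avoids substitution at C7 and retains its configuration.

**2 ⇒ 1 (C7–H).** Alcohol 2 comes from (S)-Wieland–Miescher ketone 1, which supplies C6. In this bicycle the angular methyl is axial and hydride adds anti to it, so the C7 oxygen ends up cis to the methyl and trans to the future chain. A reductive desymmetrisation of a monocyclic 2,2-disubstituted cyclohexane-1,3-dione is expected to place the hydroxyl cis to the larger substituent, the cis-fused series, and would then need an inversion at a neopentyl carbinol.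

## Roads not taken

**Alternative 1:** The cut is at both C6–CH3 bonds, tracing the target to the flat bibenzyl bis(benzamide) A1, in which the bridge and both carbocycles are already present as arenes. Forward, a two-fold dissolving-metal reduction with C-methylation of the resulting amide enolates gives the bis(1,4-cyclohexadiene) A2. The prolinol-derived amide auxiliaries (one enantiomer, selected for the configuration drawn in A2) set both C6 centres, and the diene pattern puts the C10=C11 alkenes in place.
- Merits: the bridge exists from the start, so no coupling at the hindered C11 is needed; both quaternary centres arise in one operation; the aromatic chemistry before it is cheap. In the way the bridge is made this road is better than the chosen one.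
- Weak points: no ring of either oxepane is formed. The C6 substituent in A2 is a one-carbon amide on a quaternary carbon, so the auxiliary must be cleaved and the C5–C4–C3 chain grown by two carbons at a neopentyl centre, twice. C7 arrives as an enol ether, and the derived ketone must be reduced to put oxygen cis to methyl on a mobile monocyclic substrate. The two-fold asymmetric alkylation on tetrasubstituted arenes is an extrapolation.
- Comparison: the chosen plan sets C6 and C7 by two reliable events, delivers the chain complete by ring cleavage, and has a key step that finishes both heterocycles.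

**Alternative 2:** The cut is at C11–C12 and C13–C11′, between two complete bicyclic enol triflates A3 and a distannylated two-carbon alkyne linchpin. Forward, a two-fold Stille coupling gives dienyne A4 with the whole C30 skeleton.
- Merits: maximal convergence; every stereocentre, C3 included, is set on a small bicyclic monomer. Because the union comes last, it could be run stepwise with two different halves, which would remove the statistical end-game. The chosen plan cannot match this, since the two-fold condensation keeps the molecule symmetric until the last step.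
- Weak points: the alkyne of A4 must afterwards be saturated beside two tetrasubstituted alkenes in a conjugated dienyne, through a congested cis-triene. As formulated, A4 carries two identical silyl ethers and also ends in a statistical differentiation. The coupling must succeed twice on a tetrasubstituted triflate next to a quaternary carbon. The alternative does not say how the oxepane of A3 is closed, which needs a ring-forming strategy of its own.
- Comparison: the chosen plan uses the same triflate class but couples sp3–sp2, reaching the saturated bridge without a reduction, and supplies the oxepane closure itself.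

**Alternative 3:** The cut is at both O1–C2 and both C6–C11 bonds, tracing the target to the acyclic C2-symmetric tetraepoxide A5. Forward, a silyl triflate Lewis acid triggers a two-directional cascade. Each 6,7-epoxide oxygen opens the terminal epoxide at C2 (oxepane). The resulting epoxonium ion is opened at C6 with inversion by the C10=C11 alkene (cyclohexane). Proton loss restores the alkene, giving diol A6 after desilylation.
- Merits: by far the shortest road; four rings and four bonds in one step. C3, C6 and C7 all derive from reagent-controlled epoxide stereochemistry, and the anti opening gives the trans ring fusion. In step economy it is clearly superior and the chosen plan cannot compete on brevity.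
- Weak points: A5 requires four of six similar trisubstituted alkenes of a polyene chain to be epoxidised regio- and enantioselectively, which means a purpose-built chain with differentiated alkenes. The cascade has three selectivity questions per end: seven-membered versus six-membered ether formation, stereochemical leakage at C6 if opening becomes stepwise, and the position of the alkene after proton loss. Running it in two directions compounds each. A6 still needs the same statistical mono-oxidation.
- Comparison: the chosen plan fixes each bond and alkene position by a reaction with one possible outcome (one enolisable ketone direction, one enolisable ester), so material is not divided among isomers late in the route.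

Key step: step 10

Assumption: (S)-Wieland–Miescher ketone 1 is taken as a commercial single enantiomer; atom numbers C2–C13 follow the numbering of one half defined in the first section.

## Route

Step 1
Reactants: 1 (S)-Wieland–Miescher ketone
Product: 2 (4aS,5S)-5-hydroxy-4a-methyl-4,4a,5,6,7,8-hexahydronaphthalen-2(3H)-one
Conditions: NaBH4 (0.3 equiv), EtOH, −10 °C
Reagents that add atoms: none
Why: Chemoselective 1,2-reduction of the saturated ketone (the enone is less electrophilic); hydride adds anti to the axial angular methyl, which sets C7 (S) with oxygen cis to the C6 methyl and trans to the future C5 chain.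

Step 2
Reactants: 3 methyl 2-methyl-3-oxobutanoate
Product: 4 methyl 2-diazopropanoate
Conditions: 4-acetamidobenzenesulfonyl azide, DBU, MeCN, 0 °C → rt
Reagents that add atoms: 4-acetamidobenzenesulfonyl azide, CC(=O)Nc1ccc(cc1)S(=O)(=O)N=[N+]=[N-]
Why: Deacylative diazo transfer (Regitz type): the sulfonyl azide adds to the enolate of the 2-substituted acetoacetate and the acetyl group leaves on the sulfonamide nitrogen, giving the α-diazo ester.

Step 3
Reactants: 2 (4aS,5S)-hydroxy enone; 4 methyl 2-diazopropanoate
Product: 5 methyl 2-{[(1S,8aS)-8a-methyl-6-oxo-1,2,3,4,6,7,8,8a-octahydronaphthalen-1-yl]oxy}propanoate (both epimers at the propanoate α-carbon)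
Conditions: Rh2(OAc)4 (1 mol %), CH2Cl2, rt, slow addition of 4 (2.5 equiv)
Reagents that add atoms: none
Why: Rhodium-carbenoid O–H insertion (oxonium ylide, then proton shift) makes the hindered ether without substitution at C7, so C7 keeps its configuration. The electron-poor enone is a poor partner for the electrophilic carbenoid, and the new α-centre is methylated in step 5, so it need not be controlled.

Step 4
Reactants: 5 bicyclic enone ether
Product: 6 3-[(1R,2S)-2-[(1-methoxy-1-oxopropan-2-yl)oxy]-1-methyl-6-oxocyclohexyl]propanoic acid
Conditions: O3, CH2Cl2/AcOH, −40 °C; then 30% H2O2, H2O, rt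
Reagents that add atoms: ozone, O=[O+][O-]; hydrogen peroxide, OO
Why: Ozonolysis of a cyclohexenone with oxidative work-up cleaves the C=C bond and the resulting 2-oxo acid loses CO2 (the classical enone to seco-nor keto acid degradation). This unveils the C11 ketone and the C5–C4 propanoic acid in one operation; ester and ether are inert.

Step 5
Reactants: 6 keto acid
Product: 7 3-[(1R,2S)-2-[(1-methoxy-2-methyl-1-oxopropan-2-yl)oxy]-1,5-dimethyl-6-oxocyclohexyl]propanoic acid (both epimers at the ring CHMe carbon)
Conditions: 6 added to LiN(i-Pr)2 (3.2 equiv), THF, −78 °C; MeI (6 equiv), DMPU, −78 → −20 °C; aq. HCl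
Reagents that add atoms: iodomethane, CI
Why: Enolate C-alkylation on a trianion: the acid is deprotonated first and the lithium carboxylate is not enolised at −78 °C, so C4 is protected. The ketone (enolisable only toward C10, since C6 is quaternary) and the α-alkoxy ester both form enolates and are methylated; the C10 centre becomes sp2 in step 7 and need not be controlled.

Step 6
Reactants: 7 dimethylated keto acid
Product: 8 methyl 3-[(1R,2S)-2-[(1-methoxy-2-methyl-1-oxopropan-2-yl)oxy]-1,5-dimethyl-6-oxocyclohexyl]propanoate
Conditions: MeI, K2CO3, DMF, rt
Reagents that add atoms: iodomethane, CI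
Why: Carboxylate O-alkylation (SN2 at methyl) under conditions too weakly basic to enolise the ketone or the esters.

Step 7
Reactants: 8 keto diester
Product: 9 methyl 3-[(1R,6S)-6-[(1-methoxy-2-methyl-1-oxopropan-2-yl)oxy]-1,3-dimethyl-2-(trifluoromethanesulfonyloxy)cyclohex-2-en-1-yl]propanoate
Conditions: KN(SiMe3)2 (1.1 equiv), THF, −78 °C; PhNTf2, −78 → 0 °C
Reagents that add atoms: N-phenylbis(trifluoromethanesulfonimide), O=S(=O)(N(c1ccccc1)S(=O)(=O)C(F)(F)F)C(F)(F)F
Why: Enolate O-sulfonylation: the ketone is far more acidic than the propanoate and can enolise only toward C10, so the tetrasubstituted C10=C11 enol triflate is the only regioisomer. The low temperature keeps the enolate from acylating on either ester.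

Step 8
Reactants: 9 enol triflate; 10 tributyl(vinyl)stannane
Product: 11 methyl 3-[(1S,6S)-2-ethenyl-6-[(1-methoxy-2-methyl-1-oxopropan-2-yl)oxy]-1,3-dimethylcyclohex-2-en-1-yl]propanoate
Conditions: Pd(PPh3)4 (5 mol %), LiCl, THF, 65 °C
Reagents that add atoms: none
Why: Stille coupling of a cyclohexenyl triflate with a vinylstannane, with chloride assisting transmetalation. It forms C11–C12 with the alkene position fixed by the triflate; esters and ether are inert.

Step 9
Reactants: 11 diene; 9 enol triflate
Product: 13 dimethyl 3,3′-{ethane-1,2-diylbis[(1S,6S)-6-[(1-methoxy-2-methyl-1-oxopropan-2-yl)oxy]-1,3-dimethylcyclohex-2-ene-2,1-diyl]}dipropanoate, via alkylborane 12 (not isolated)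
Conditions: 9-BBN dimer, THF, 0 °C → rt; then 9, PdCl2(dppf) (10 mol %), AsPh3, Cs2CO3, DMF/H2O, 50 °C
Reagents that add atoms: none
Why: 9-BBN hydroborates only the monosubstituted vinyl group, with boron on the terminal carbon; the tetrasubstituted alkene and the esters are inert at room temperature. B-alkyl Suzuki–Miyaura coupling of the primary alkylborane with a second equivalent of triflate then forms the C13–C11′ bond and gives the saturated bridge without any reduction step.

Step 10
Reactants: 13 C2-symmetric tetraester
Product: 14 dimethyl 6,6′-(ethane-1,2-diyl)bis[(5aS,9aS)-3-hydroxy-2,2,5a,7-tetramethyl-2,5,5a,8,9,9a-hexahydro-1-benzoxepine-4-carboxylate] (bis(β-keto ester), written as the bis-enol)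
Conditions: slow addition of 13 to KN(SiMe3)2 (5 equiv), THF, 0.005 M, −78 → 0 °C; then AcOH
Reagents that add atoms: none
Why: Potassium hexamethyldisilazide removes a proton from C4 and C4′, the only ester α-hydrogens in 13 (each isobutyrate carbon C2 is fully substituted), so each propanoate enolate can only be the donor and each isobutyrate carbonyl C3 only the acceptor. Addition of the enolate carbon to C3, loss of methoxide and immediate deprotonation of the doubly activated C4–H of the β-keto ester drive both condensations to the dipotassium bis-enolate, which is protonated to 14 on quenching. The closest known reaction type is the Dieckmann condensation of diesters to seven-membered cyclic β-keto esters under dilution, including ether-tethered diesters that give 3-oxo-oxacycloalkane carboxylates. Each oxepanone closes in the 7-exo-trig mode, the enolate double bond lying outside the new ring. The two arms are trans on C6 and C7 and can both be pseudo-equatorial on the half-chair cyclohexene, so the trans-fused ring forms without strain, and the geminal methyl groups on C2 favour the folded conformer. No lasting stereocentre is created: C4 is planar in the enol and ceases to be a stereocentre in step 11, while C6 and C7 are not touched. The step needs donor/acceptor regioselectivity, secured by the missing α-hydrogen of the isobutyrate, and intra- over intermolecular condensation, secured by high dilution and slow addition; the base is in excess because each ring consumes two equivalents.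

Step 11
Reactants: 14 bis(β-keto ester)
Product: 15 6,6′-(ethane-1,2-diyl)bis[(5aS,9aS)-2,2,5a,7-tetramethyl-4,5,5a,8,9,9a-hexahydro-1-benzoxepin-3(2H)-one]
Conditions: LiCl, H2O, DMSO, 140 °C
Reagents that add atoms: none
Why: Krapcho demethoxycarbonylation: chloride dealkylates each methyl ester, the β-keto carboxylate loses CO2 and water protonates the enolate. The neutral conditions leave the tetrasubstituted alkenes and the α-alkoxy ketones untouched.

Step 12
Reactants: 15 C2-symmetric diketone
Product: 16 target
Conditions: (S)-2-methyl-CBS-oxazaborolidine (0.2 equiv), catecholborane (1.0 equiv), toluene, −78 °C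
Reagents that add atoms: none
Why: Corey–Bakshi–Shibata reduction: the (S)-oxazaborolidine treats the fully substituted C2 as the large group and the C4 methylene as the small one and delivers hydride to the face that gives the (3R)-carbinol. One equivalent of a one-hydride borane limits the reduction to a statistical mixture, from which 16 is separated while 15 and the over-reduced diol (after re-oxidation) are recycled.

## Compound list

1 | (S)-Wieland–Miescher ketone, (8aS)-8a-methyl-3,4,8,8a-tetrahydronaphthalene-1,6(2H,7H)-dione | C[C@]12CCC(=O)C=C1CCCC2=O | starting material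
2 | (4aS,5S)-5-hydroxy-4a-methyl-4,4a,5,6,7,8-hexahydronaphthalen-2(3H)-one | C[C@]12CCC(=O)C=C1CCC[C@@H]2O | intermediate
3 | methyl 2-methyl-3-oxobutanoate | CC(=O)C(C)C(=O)OC | starting material
4 | methyl 2-diazopropanoate | CC(=[N+]=[N-])C(=O)OC | intermediate
5 | methyl 2-{[(1S,8aS)-8a-methyl-6-oxo-1,2,3,4,6,7,8,8a-octahydronaphthalen-1-yl]oxy}propanoate (epimers at the propanoate α-carbon) | C[C@]12CCC(=O)C=C1CCC[C@@H]2OC(C)C(=O)OC | intermediate
6 | 3-[(1R,2S)-2-[(1-methoxy-1-oxopropan-2-yl)oxy]-1-methyl-6-oxocyclohexyl]propanoic acid | C[C@]1(CCC(=O)O)C(=O)CCC[C@@H]1OC(C)C(=O)OC | intermediate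
7 | 3-[(1R,2S)-2-[(1-methoxy-2-methyl-1-oxopropan-2-yl)oxy]-1,5-dimethyl-6-oxocyclohexyl]propanoic acid (C5 epimers) | C[C@]1(CCC(=O)O)C(=O)C(C)CC[C@@H]1OC(C)(C)C(=O)OC | intermediate
8 | methyl 3-[(1R,2S)-2-[(1-methoxy-2-methyl-1-oxopropan-2-yl)oxy]-1,5-dimethyl-6-oxocyclohexyl]propanoate (C5 epimers) | C[C@]1(CCC(=O)OC)C(=O)C(C)CC[C@@H]1OC(C)(C)C(=O)OC | intermediate
9 | methyl 3-[(1R,6S)-6-[(1-methoxy-2-methyl-1-oxopropan-2-yl)oxy]-1,3-dimethyl-2-(trifluoromethanesulfonyloxy)cyclohex-2-en-1-yl]propanoate | C[C@]1(CCC(=O)OC)C(OS(=O)(=O)C(F)(F)F)=C(C)CC[C@@H]1OC(C)(C)C(=O)OC | intermediate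
10 | tributyl(vinyl)stannane | C=C[Sn](CCCC)(CCCC)CCCC | starting material
11 | methyl 3-[(1S,6S)-2-ethenyl-6-[(1-methoxy-2-methyl-1-oxopropan-2-yl)oxy]-1,3-dimethylcyclohex-2-en-1-yl]propanoate | C[C@]1(CCC(=O)OC)C(C=C)=C(C)CC[C@@H]1OC(C)(C)C(=O)OC | intermediate
12 | methyl 3-[(1S,6S)-2-[2-(9-borabicyclo[3.3.1]nonan-9-yl)ethyl]-6-[(1-methoxy-2-methyl-1-oxopropan-2-yl)oxy]-1,3-dimethylcyclohex-2-en-1-yl]propanoate | C[C@]1(CCC(=O)OC)C(CCB2C3CCCC2CCC3)=C(C)CC[C@@H]1OC(C)(C)C(=O)OC | intermediate
13 | dimethyl 3,3′-{ethane-1,2-diylbis[(1S,6S)-6-[(1-methoxy-2-methyl-1-oxopropan-2-yl)oxy]-1,3-dimethylcyclohex-2-ene-2,1-diyl]}dipropanoate | CC1=C(CCC2=C(C)CC[C@H](OC(C)(C)C(=O)OC)[C@@]2(C)CCC(=O)OC)[C@](C)(CCC(=O)OC)[C@@H](OC(C)(C)C(=O)OC)CC1 | intermediate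
14 | dimethyl 6,6′-(ethane-1,2-diyl)bis[(5aS,9aS)-3-hydroxy-2,2,5a,7-tetramethyl-2,5,5a,8,9,9a-hexahydro-1-benzoxepine-4-carboxylate] (bis-enol form) | CC1=C(CCC2=C(C)CC[C@@H]3OC(C)(C)C(O)=C(C(=O)OC)C[C@@]23C)[C@]2(C)CC(C(=O)OC)=C(O)C(C)(C)O[C@H]2CC1 | intermediate
15 | 6,6′-(ethane-1,2-diyl)bis[(5aS,9aS)-2,2,5a,7-tetramethyl-4,5,5a,8,9,9a-hexahydro-1-benzoxepin-3(2H)-one] | CC1=C(CCC2=C(C)CC[C@@H]3OC(C)(C)C(=O)CC[C@@]23C)[C@]2(C)CCC(=O)C(C)(C)O[C@H]2CC1 | intermediate
16 | (5aS,9aS)-6-{2-[(3R,5aS,9aS)-3-hydroxy-2,2,5a,7-tetramethyl-2,3,4,5,5a,8,9,9a-octahydro-1-benzoxepin-6-yl]ethyl}-2,2,5a,7-tetramethyl-4,5,5a,8,9,9a-hexahydro-1-benzoxepin-3(2H)-one | CC1=C(CCC2=C(C)CC[C@@H]3OC(C)(C)[C@H](O)CC[C@@]23C)[C@]2(C)CCC(=O)C(C)(C)O[C@H]2CC1 | target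

## Step count and risks

Total: 12 steps. Longest linear sequence: 11 steps from 1 (steps 1 and 3–12); step 2 prepares reagent 4.

**Step 10 (key step).** Addition to the isobutyrate carbonyl, which sits on a fully substituted carbon, may be slow. Intermolecular Claisen condensation could then compete, or the reaction could stall after the first ring closure.
Fallback, from 13 to 15:
- The two unhindered propanoate esters of 13 are saponified selectively (LiOH, THF/H2O, 0 °C; the isobutyrates are shielded by their fully substituted α-carbon), giving the diacid diester F1.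
- LiN(i-Pr)2 (two equivalents per acid) converts each acid into its enediolate, a much stronger carbon nucleophile than the ester enolate, which acylates on the neighbouring isobutyrate.
- The resulting bis(β-keto acid) F2 decarboxylates on acidic work-up and gentle warming, giving diketone 15 directly and bypassing 14 and step 11.
- The bonds formed (C3–C4, C3′–C4′) and the rings closed are the same.

**Step 5.** Proton transfer between the three anionic sites and the methylated products may occur during alkylation. This would leave the alkoxy ester partly unmethylated, put a second methyl on C10, or, if the carboxylate is enolised, methylate C4.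
Fallback, from 6 to 8:
- Carbodiimide esterification of 6 with (3-methyloxetan-3-yl)methanol gives the oxetanyl ester F3.
- BF3·OEt2 rearranges it to the 4-methyl-2,6,7-trioxabicyclo[2.2.2]octane ortho ester F4, whose chain has no acidic α-hydrogen.
- LiN(i-Pr)2 (2.2 equiv) and iodomethane then methylate C10 and the alkoxypropanoate as a simple dianion, giving F5.
- Acidic methanolysis opens the ortho ester and transesterifies it to the methyl ester, returning to 8.

**Step 3.** A 1,2-hydride shift in the rhodium carbenoid (to methyl acrylate) and carbene dimerisation may outrun O–H insertion at the hindered neopentyl-type alcohol.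
Fallback, from 2 to 5:
- Rh2(OAc)4-catalysed O–H insertion with dimethyl diazomalonate, a carbenoid with no β-hydrogen, gives the alkoxymalonate F6.
- K2CO3 and iodomethane methylate only the malonate carbon, giving F7.
- Krapcho removal of one ester group (LiCl, wet DMSO, heat) returns to 5.

**Step 9.** Oxidative addition and transmetalation at the tetrasubstituted triflate beside quaternary C6 may be slow. Protodeboronation, β-hydride elimination from the alkylpalladium species, or hydrolysis of the triflate could then take over.
Fallback, from 9 to 13:
- Two equivalents of 9 are joined by two-fold Stille coupling with bis(tributylstannyl)acetylene (Pd(PPh3)4, LiCl), giving the dienyne F8.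
- Diimide (from p-toluenesulfonyl hydrazide and NaOAc) saturates the alkyne through the cis-alkene and leaves the tetrasubstituted ring alkenes alone, returning to 13.

**Step 12.** Over-reduction gives a statistical mixture. Facial selectivity may also be eroded if the ring's own bias or coordination of the ether oxygen to boron opposes the catalyst.
Fallback, from 15 to 16:
- Both ketones are reduced with excess reagent ((S)-oxazaborolidine, BH3·SMe2), giving the C2-symmetric (3R,3′R)-diol F9 (the same compound as A6). Stereochemical purification is done at this symmetric stage.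
- One hydroxyl is then oxidised with one equivalent of Dess–Martin periodinane to give 16; diol and diketone are recycled.
- This separates the stereocontrol from the statistical event.

## Further compounds

F1 | step 10 | 3,3′-{ethane-1,2-diylbis[(1S,6S)-6-[(1-methoxy-2-methyl-1-oxopropan-2-yl)oxy]-1,3-dimethylcyclohex-2-ene-2,1-diyl]}dipropanoic acid | CC1=C(CCC2=C(C)CC[C@H](OC(C)(C)C(=O)OC)[C@@]2(C)CCC(=O)O)[C@](C)(CCC(=O)O)[C@@H](OC(C)(C)C(=O)OC)CC1
F2 | step 10 | 6,6′-(ethane-1,2-diyl)bis[(5aS,9aS)-2,2,5a,7-tetramethyl-3-oxo-2,3,4,5,5a,8,9,9a-octahydro-1-benzoxepine-4-carboxylic acid] | CC1=C(CCC2=C(C)CC[C@@H]3OC(C)(C)C(=O)C(C(=O)O)C[C@@]23C)[C@]2(C)CC(C(=O)O)C(=O)C(C)(C)O[C@H]2CC1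
F3 | step 5 | (3-methyloxetan-3-yl)methyl 3-[(1R,2S)-2-[(1-methoxy-1-oxopropan-2-yl)oxy]-1-methyl-6-oxocyclohexyl]propanoate | C[C@]1(CCC(=O)OCC2(C)COC2)C(=O)CCC[C@@H]1OC(C)C(=O)OC
F4 | step 5 | methyl 2-{[(1S,2R)-2-methyl-2-[2-(4-methyl-2,6,7-trioxabicyclo[2.2.2]octan-1-yl)ethyl]-3-oxocyclohexyl]oxy}propanoate | C[C@]1(CCC23OCC(C)(CO2)CO3)C(=O)CCC[C@@H]1OC(C)C(=O)OC
F5 | step 5 | methyl 2-{[(1S,2R)-2,4-dimethyl-2-[2-(4-methyl-2,6,7-trioxabicyclo[2.2.2]octan-1-yl)ethyl]-3-oxocyclohexyl]oxy}-2-methylpropanoate | C[C@]1(CCC23OCC(C)(CO2)CO3)C(=O)C(C)CC[C@@H]1OC(C)(C)C(=O)OC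
F6 | step 3 | dimethyl 2-{[(1S,8aS)-8a-methyl-6-oxo-1,2,3,4,6,7,8,8a-octahydronaphthalen-1-yl]oxy}propanedioate | C[C@]12CCC(=O)C=C1CCC[C@@H]2OC(C(=O)OC)C(=O)OC
F7 | step 3 | dimethyl 2-methyl-2-{[(1S,8aS)-8a-methyl-6-oxo-1,2,3,4,6,7,8,8a-octahydronaphthalen-1-yl]oxy}propanedioate | C[C@]12CCC(=O)C=C1CCC[C@@H]2OC(C)(C(=O)OC)C(=O)OC
F8 | step 9 | dimethyl 3,3′-{ethyne-1,2-diylbis[(1S,6S)-6-[(1-methoxy-2-methyl-1-oxopropan-2-yl)oxy]-1,3-dimethylcyclohex-2-ene-2,1-diyl]}dipropanoate | CC1=C(C#CC2=C(C)CC[C@H](OC(C)(C)C(=O)OC)[C@@]2(C)CCC(=O)OC)[C@](C)(CCC(=O)OC)[C@@H](OC(C)(C)C(=O)OC)CC1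
F9 | step 12 | 6,6′-(ethane-1,2-diyl)bis[(3R,5aS,9aS)-2,2,5a,7-tetramethyl-2,3,4,5,5a,8,9,9a-octahydro-1-benzoxepin-3-ol] | CC1=C(CCC2=C(C)CC[C@@H]3OC(C)(C)[C@H](O)CC[C@@]23C)[C@]2(C)CC[C@@H](O)C(C)(C)O[C@H]2CC1
A1 | alternative 1 | 1,2-bis[3-methoxy-6-methyl-2-{[2-(methoxymethyl)pyrrolidin-1-yl]carbonyl}phenyl]ethane (the structures of A1 and A2 do not show the hand of the auxiliary) | COc1ccc(C)c(CCc2c(C)ccc(OC)c2C(=O)N2CCCC2COC)c1C(=O)N1CCCC1COC
A2 | alternative 1 | C2-symmetric bis(1,4-cyclohexadiene) with C6 methyl/amide quaternary centres, C7 methyl enol ethers and C10=C11 alkenes | CC1=C(CCC2=C(C)CC=C(OC)[C@@]2(C)C(=O)N2CCCC2COC)[C@](C)(C(=O)N2CCCC2COC)C(OC)=CC1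
A3 | alternative 2 | (3R,5aR,9aS)-3-[(tert-butyldimethylsilyl)oxy]-2,2,5a,7-tetramethyl-2,3,4,5,5a,8,9,9a-octahydro-1-benzoxepin-6-yl trifluoromethanesulfonate | CC1=C(OS(=O)(=O)C(F)(F)F)[C@]2(C)CC[C@@H](O[Si](C)(C)C(C)(C)C)C(C)(C)O[C@H]2CC1
A4 | alternative 2 | 1,2-bis[(3R,5aS,9aS)-3-[(tert-butyldimethylsilyl)oxy]-2,2,5a,7-tetramethyl-2,3,4,5,5a,8,9,9a-octahydro-1-benzoxepin-6-yl]ethyne | CC1=C(C#CC2=C(C)CC[C@@H]3OC(C)(C)[C@H](O[Si](C)(C)C(C)(C)C)CC[C@@]23C)[C@]2(C)CC[C@@H](O[Si](C)(C)C(C)(C)C)C(C)(C)O[C@H]2CC1
A5 | alternative 3 | C2-symmetric 2,3:6,7:18,19:22,23-tetraepoxide of the all-trans squalene chain, 10,11- and 14,15-alkenes retained, configured as in the SMILES | CC1(C)O[C@@H]1CC[C@]2(C)O[C@H]2CC/C(C)=C/CC/C=C(C)/CC[C@@H]3O[C@@]3(C)CC[C@H]4OC4(C)C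
A6 | alternative 3 | 6,6′-(ethane-1,2-diyl)bis[(3R,5aS,9aS)-2,2,5a,7-tetramethyl-2,3,4,5,5a,8,9,9a-octahydro-1-benzoxepin-3-ol] | CC1=C(CCC2=C(C)CC[C@@H]3OC(C)(C)[C@H](O)CC[C@@]23C)[C@]2(C)CC[C@@H](O)C(C)(C)O[C@H]2CC1
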